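**Plan**
1. Numbering: ring A is C1(Me)–C2(OAc)–C3–C4(OH)(iPr)–C5; ring B is C5–C6(OAng)–C7–C8(Me)=C9–C10(OBz)–C1. Retrosynthetic cuts, in order: the three ester C–O bonds; C8=C9 (ring-closing metathesis); C9–C10 and C6–C7 (vinyl and methallyl additions to aldehydes); C1–C5 (anodic coupling of the C1=C10 and C5=C6 enol ethers).
2. Enabling feature: C1–C6 with the C1 methyl and the C4 isopropyl are the ten carbons of terpinen-4-ol, and C6 and C10 are 1,4-dioxygenated across the C1–C5 ring-fusion bond, which is the pattern an oxidative coupling of two enol ethers delivers directly.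
3. Forward: the terpene ring is opened between C1 and C6, C2 is oxygenated, C10 is added by Wittig reaction and both carbonyls become methyl enol ethers; ring A closes by the anodic C1–C5 coupling; ring B is then built on C6 and C10 and closed by metathesis.
4. Stereochemistry: C4 from (S)-terpinen-4-ol; C2 from D-proline aminoxylation; C1 and C5 from C2 and C4 in the electrolysis; C6 from a magnesium chelate with the C4 alkoxide; C10 from Luche reduction anti to the C1 methyl.

Key step: step 8

Assumption: (S)-(+)-terpinen-4-ol is used in high enantiomeric purity, and enol ethers 10 and 11 are carried as E/Z mixtures (E isomers drawn).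

Step 1
Reactants: 1 (S)-terpinen-4-ol
Product: 2 (S)-terpinen-4-ol triethylsilyl ether
Conditions: Et3SiOTf, 2,6-lutidine, CH2Cl2, 0 °C
Reagents that add atoms: triethylsilyl triflate, CC[Si](CC)(CC)OS(=O)(=O)C(F)(F)F
Why: O-silylation of the hindered tertiary alcohol with a silyl triflate masks the hydroxyl, which would otherwise ketalise onto the C1 ketone after ring cleavage and trap the radical cation in step 8; no stereocentre is touched.

Step 2
Reactants: 2 (S)-terpinen-4-ol triethylsilyl ether
Product: 4 keto acetal, via keto aldehyde 3 (not isolated)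
Conditions: O3, CH2Cl2/MeOH, −78 °C; Me2S, −78 °C → rt; then HC(OMe)3, CeCl3·7H2O (cat.), rt
Reagents that add atoms: ozone, [O-][O+]=O; trimethyl orthoformate, COC(OC)OC; methanol, CO
Why: Ozonolysis of the trisubstituted ring alkene (C1=C6 in skeleton numbering) with reductive work-up gives the methyl ketone and the aldehyde, and CeCl3-catalysed acetalisation with orthoformate is known to protect an aldehyde beside a ketone, whichever way the primary ozonide fragments.

Step 3
Reactants: 4 keto acetal; 5 nitrosobenzene
Product: 6 α-anilinoxy ketone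
Conditions: PhNO (slow addition), D-proline (30 mol%), DMF, 0 °C
Reagents that add atoms: nitrosobenzene, O=Nc1ccccc1
Why: Proline-catalysed α-aminoxylation (enamine catalysis, O-selective nitroso aldol reaction) should occur at the C2 methylene through the more substituted enamine, and D-proline should deliver oxygen to the face that gives (2S), the catalyst overriding the remote C4 centre.

Step 4
Reactants: 6 α-anilinoxy ketone
Product: 7 α-hydroxy ketone
Conditions: H2 (1 atm), Pd/C, EtOAc, rt
Reagents that add atoms: none
Why: Hydrogenolysis of the weak N–O bond should free the α-hydroxy ketone under neutral conditions that leave ketone, acetal and silyl ether untouched.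

Step 5
Reactants: 7 α-hydroxy ketone
Product: 8 α-silyloxy ketone
Conditions: t-BuMe2SiCl, imidazole, DMF, rt
Reagents that add atoms: tert-butyldimethylsilyl chloride, CC(C)(C)[Si](C)(C)Cl
Why: Silylation of the secondary alcohol under mild base avoids enolisation of the α-hydroxy ketone and so keeps C2 intact.

Step 6
Reactants: 8 α-silyloxy ketone; 9 (methoxymethyl)triphenylphosphonium chloride
Product: 10 enol ether acetal
Conditions: 9, KN(SiMe3)2, THF, 0 °C; then 8, 0 °C → rt
Reagents that add atoms: (methoxymethyl)triphenylphosphonium chloride, COC[P+](c1ccccc1)(c1ccccc1)c1ccccc1.[Cl-]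
Why: Wittig methoxymethylenation of the methyl ketone adds C10; α-silyloxy ketones are known to olefinate with unstabilised ylides without loss of the α-stereocentre, and the enol ether geometry does not affect the constitution of the later product.

Step 7
Reactants: 10 enol ether acetal
Product: 11 bis(enol ether)
Conditions: Me3SiOTf, i-Pr2NEt (excess), CH2Cl2, −30 → 0 °C; work-up and chromatography buffered with Et3N
Reagents that add atoms: none
Why: Silyl-triflate-promoted loss of methanol from a dimethyl acetal in the presence of a hindered amine (acetal-to-enol-ether elimination) should give the C5=C6 enol ether, the excess amine removing the C5 proton before the C1=C10 enol ether can add to the oxocarbenium ion.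

Step 8
Reactants: 11 bis(enol ether)
Product: 12 cyclopentane bis(dimethyl acetal)
Conditions: reticulated vitreous carbon anode, Pt cathode, undivided cell, constant current, 2.2 F/mol, 0.1 M LiClO4 in MeOH/CH2Cl2 (1:4), 2,6-lutidine, rt
Reagents that add atoms: methanol, CO
Why: One-electron oxidation at the anode turns the more electron-rich trisubstituted C1=C10 enol ether into a radical cation, C5 of the second enol ether adds to C1, methanol traps the C6 oxocarbenium ion, and the C10 radical is oxidised again and trapped likewise, so C6 and C10 emerge as dimethyl acetals; this is the known intramolecular anodic coupling of two enol ethers, which also forms quaternary carbons. Ring A closes in a 5-exo-trig mode with respect to both π bonds, C10 and C6 staying outside the new ring. C1 is controlled by C2: A(1,2) strain with the C1 methyl keeps the bulky silyloxy group out of the outside position, so the C2–O bond eclipses C1=C10 next to the small C10–H with the methoxy group turned away, and C5, arriving from the side of C3, bonds to the face that leaves C10 cis to the C2 oxygen. C5 is controlled by C4: the isopropyl group takes the uncrowded outside position next to C5–H, which leaves C6 cis to the C4 oxygen and anti to C10, and C5 stays correctable later because it becomes α to the C6 aldehyde. The step needs face selectivity at the non-epimerisable quaternary C1 and bond formation through carbon rather than oxygen; the matched demands of C2 and C4 (silyloxy at C2 and isopropyl at C4 pseudo-equatorial in a chair-like array, the two methoxy-bearing termini anti) and the absence of any free hydroxyl should secure both. Both geometric isomers of each enol ether lead to the same constitution, since C6 and C10 end as acetal carbons.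

Step 9
Reactants: 12 cyclopentane bis(dimethyl acetal)
Product: 14 C6 aldehyde, via C6 lutidinium salt 13 (not isolated)
Conditions: Et3SiOTf, 2,6-lutidine, CH2Cl2, 0 °C; then H2O, rt
Reagents that add atoms: water, O
Why: Silyl triflate and 2,6-lutidine convert an aldehyde dimethyl acetal into a pyridinium salt that water cleaves to the aldehyde without acid; the pyridine must attack the acetal carbon, which at C10 is neopentyl and shielded by the cis silyl ether, so the C6 acetal should react first.

Step 10
Reactants: 14 C6 aldehyde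
Product: 15 β-hydroxy aldehyde
Conditions: HF·pyridine, pyridine, THF, 0 °C
Reagents that add atoms: none
Why: Buffered fluoride should remove the triethylsilyl group faster than the hindered tert-butyldimethylsilyl ether (selective desilylation), freeing the C4 hydroxyl needed as a chelating group while the C10 acetal stays closed.

Step 11
Reactants: 15 β-hydroxy aldehyde; 16 methallylmagnesium chloride
Product: 17 homoallylic diol
Conditions: MgBr2·OEt2, CH2Cl2, −78 °C; then 16 (THF solution), −78 °C
Reagents that add atoms: methallylmagnesium chloride, CC(=C)C[Mg]Cl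
Why: Chelation-controlled Grignard addition (Cram chelate model): the C4 magnesium alkoxide and the aldehyde oxygen form a six-membered chelate cis-fused to ring A, and the methallyl group should add from the open face on the side of C5–H, which sets (6S).

Step 12
Reactants: 17 homoallylic diol; 18 angelic acid
Product: 19 C6 angelate
Conditions: 18, 2,4,6-trichlorobenzoyl chloride, Et3N, toluene, rt; then 17, 80 °C
Reagents that add atoms: angelic acid, C/C=C(/C)C(=O)O
Why: Esterification through the preformed mixed 2,4,6-trichlorobenzoic anhydride without DMAP (Yamaguchi-type) should acylate the secondary C6 hydroxyl only, the tertiary C4 hydroxyl being inert, and this variant is the one known to preserve the Z geometry of angelic acid.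

Step 13
Reactants: 19 C6 angelate
Product: 20 C2 hydroxy C10 aldehyde
Conditions: 48% aq. HF, MeCN, rt
Reagents that add atoms: water, O
Why: Aqueous HF should cleave the silyl ether and hydrolyse the dimethyl acetal in one operation; the resulting β-hydroxy aldehyde cannot dehydrate because C1 is quaternary, and esters and alkene tolerate the dilute acid.

Step 14
Reactants: 20 C2 hydroxy C10 aldehyde; 21 acetic anhydride
Product: 22 C2 acetate C10 aldehyde
Conditions: Ac2O, pyridine, DMAP (cat.), CH2Cl2, 0 °C
Reagents that add atoms: acetic anhydride, CC(=O)OC(C)=O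
Why: DMAP-catalysed acetylation of the only secondary hydroxyl; the tertiary C4 hydroxyl and the aldehyde should not react.

Step 15
Reactants: 22 C2 acetate C10 aldehyde; 23 vinyl bromide
Product: 24 C10 vinyl carbinol
Conditions: vinyl bromide, CrCl2, NiCl2 (cat.), DMF, rt
Reagents that add atoms: vinyl bromide, C=CBr
Why: Nozaki–Hiyama–Kishi vinylation adds a vinylchromium reagent to the hindered aldehyde and tolerates both esters and the free tertiary alcohol; the C10 configuration is left open because steps 17 and 18 reset it.

Step 16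
Reactants: 24 C10 vinyl carbinol
Product: 25 hydroazulenol
Conditions: second-generation Grubbs catalyst (H2IMes)(PCy3)Cl2Ru=CHPh (5 mol%), CH2Cl2, 40 °C
Reagents that add atoms: none
Why: Ring-closing metathesis between the vinyl group and the 1,1-disubstituted methallyl alkene should close the seven-membered ring B and place the trisubstituted double bond at C8=C9 directly, the electron-poor trisubstituted angelate alkene taking no part.

Step 17
Reactants: 25 hydroazulenol
Product: 26 hydroazulenone
Conditions: Dess–Martin periodinane, CH2Cl2, rt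
Reagents that add atoms: none
Why: Dess–Martin oxidation of the secondary allylic alcohol gives the conjugated cycloheptenone and removes the undefined C10 centre; the tertiary alcohol cannot be oxidised.

Step 18
Reactants: 26 hydroazulenone
Product: 27 C10 allylic alcohol
Conditions: NaBH4, CeCl3·7H2O, MeOH, −78 °C
Reagents that add atoms: none
Why: Luche reduction (1,2-reduction of the enone): hydride should attack C10 anti to the axial angular methyl on C1, giving the (10S) alcohol cis to that methyl, and the esters are not reduced.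

Step 19
Reactants: 27 C10 allylic alcohol; 28 benzoyl chloride
Product: 29 CNP0248576.1
Conditions: BzCl, pyridine, DMAP (cat.), CH2Cl2, 0 °C → rt
Reagents that add atoms: benzoyl chloride, O=C(Cl)c1ccccc1
Why: DMAP-catalysed benzoylation of the secondary allylic alcohol; the hindered tertiary C4 hydroxyl stays free, as in the target.

**Compound list** (skeleton numbering; TBS = tert-butyldimethylsilyl, TES = triethylsilyl)

1 | (S)-terpinen-4-ol, (S)-1-isopropyl-4-methylcyclohex-3-en-1-ol | CC1=CC[C@](O)(C(C)C)CC1 | starting material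
2 | (S)-terpinen-4-ol triethylsilyl ether | CC1=CC[C@](O[Si](CC)(CC)CC)(C(C)C)CC1 | intermediate
3 | keto aldehyde, (S)-3-isopropyl-6-oxo-3-(triethylsilyloxy)heptanal | CC(=O)CC[C@@](O[Si](CC)(CC)CC)(C(C)C)CC=O | intermediate
4 | keto acetal, (S)-5-isopropyl-7,7-dimethoxy-5-(triethylsilyloxy)heptan-2-one | CC(=O)CC[C@@](O[Si](CC)(CC)CC)(C(C)C)CC(OC)OC | intermediate
5 | nitrosobenzene | O=Nc1ccccc1 | starting material
6 | α-anilinoxy ketone, (3S,5S)-3-(phenylaminooxy) derivative of 4 (oxygen on skeleton C2) | CC(=O)[C@@H](ONc1ccccc1)C[C@@](O[Si](CC)(CC)CC)(C(C)C)CC(OC)OC | intermediate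
7 | α-hydroxy ketone, (3S,5S)-3-hydroxy derivative of 4 | CC(=O)[C@@H](O)C[C@@](O[Si](CC)(CC)CC)(C(C)C)CC(OC)OC | intermediate
8 | α-silyloxy ketone, TBS ether of 7 | CC(=O)[C@@H](O[Si](C)(C)C(C)(C)C)C[C@@](O[Si](CC)(CC)CC)(C(C)C)CC(OC)OC | intermediate
9 | (methoxymethyl)triphenylphosphonium chloride | COC[P+](c1ccccc1)(c1ccccc1)c1ccccc1.[Cl-] | starting material
10 | enol ether acetal, MeO–C10H=C1(Me)–C2H(OTBS)–C3H2–C4(OTES)(iPr)–C5H2–C6H(OMe)2, (2S,4S), E drawn | CO/C=C(C)/[C@@H](O[Si](C)(C)C(C)(C)C)C[C@@](O[Si](CC)(CC)CC)(C(C)C)CC(OC)OC | intermediate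
11 | bis(enol ether), MeO–C10H=C1(Me)–C2H(OTBS)–C3H2–C4(OTES)(iPr)–C5H=C6H–OMe, (2S,4R), E,E drawn | CO/C=C(C)/[C@@H](O[Si](C)(C)C(C)(C)C)C[C@@](O[Si](CC)(CC)CC)(C(C)C)/C=C/OC | intermediate
12 | cyclopentane bis(dimethyl acetal), (1R,2S,4R,5R): C1 bears Me and C10H(OMe)2, C5 bears C6H(OMe)2 trans to the C10 arm; C2–OTBS cis to the C10 arm; C4–OTES cis to the C6 arm, C4-iPr cis to C2–OTBS | COC(OC)[C@@]1(C)[C@@H](O[Si](C)(C)C(C)(C)C)C[C@@](O[Si](CC)(CC)CC)(C(C)C)[C@@H]1C(OC)OC | intermediate
13 | C6 lutidinium salt, N-(C6 α-methoxyalkyl)-2,6-lutidinium triflate of 12 (C6 epimers) | COC(OC)[C@@]1(C)[C@@H](O[Si](C)(C)C(C)(C)C)C[C@@](O[Si](CC)(CC)CC)(C(C)C)[C@@H]1C(OC)[n+]1c(C)cccc1C.[O-]S(=O)(=O)C(F)(F)F | intermediate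
14 | C6 aldehyde (C4–OTES, C2–OTBS, C10 dimethyl acetal), ring stereocentres as in 12 | COC(OC)[C@@]1(C)[C@@H](O[Si](C)(C)C(C)(C)C)C[C@@](O[Si](CC)(CC)CC)(C(C)C)[C@@H]1C=O | intermediate
15 | β-hydroxy aldehyde (free C4–OH, C6 aldehyde, C2–OTBS, C10 dimethyl acetal) | COC(OC)[C@@]1(C)[C@@H](O[Si](C)(C)C(C)(C)C)C[C@@](O)(C(C)C)[C@@H]1C=O | intermediate
16 | methallylmagnesium chloride | CC(=C)C[Mg]Cl | starting material
17 | homoallylic diol, (1R,2S,4R,5S,6S): C6H(OH)–CH2–C(Me)=CH2 on C5, free C4–OH | COC(OC)[C@@]1(C)[C@@H](O[Si](C)(C)C(C)(C)C)C[C@@](O)(C(C)C)[C@@H]1[C@@H](O)CC(C)=C | intermediate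
18 | angelic acid, (Z)-2-methylbut-2-enoic acid | C/C=C(/C)C(=O)O | starting material
19 | C6 angelate of 17 | COC(OC)[C@@]1(C)[C@@H](O[Si](C)(C)C(C)(C)C)C[C@@](O)(C(C)C)[C@@H]1[C@@H](OC(=O)/C(C)=C\C)CC(C)=C | intermediate
20 | C2 hydroxy C10 aldehyde (C6 angelate, free C2–OH and C4–OH) | O=C[C@@]1(C)[C@@H](O)C[C@@](O)(C(C)C)[C@@H]1[C@@H](OC(=O)/C(C)=C\C)CC(C)=C | intermediate
21 | acetic anhydride | CC(=O)OC(C)=O | starting material
22 | C2 acetate C10 aldehyde | O=C[C@@]1(C)[C@@H](OC(C)=O)C[C@@](O)(C(C)C)[C@@H]1[C@@H](OC(=O)/C(C)=C\C)CC(C)=C | intermediate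
23 | vinyl bromide | C=CBr | starting material
24 | C10 vinyl carbinol (C10 epimers, C10 left undefined) | C=CC(O)[C@@]1(C)[C@@H](OC(C)=O)C[C@@](O)(C(C)C)[C@@H]1[C@@H](OC(=O)/C(C)=C\C)CC(C)=C | intermediate
25 | hydroazulenol, trans-fused rings A and B with C8=C9, C10–OH (epimers), C6–OAng, C2–OAc, C4–OH | C/C=C(/C)C(=O)O[C@H]1CC(C)=CC(O)[C@@]2(C)[C@@H](OC(C)=O)C[C@@](O)(C(C)C)[C@H]12 | intermediate
26 | hydroazulenone, C10 ketone conjugated with C8=C9 | C/C=C(/C)C(=O)O[C@H]1CC(C)=CC(=O)[C@@]2(C)[C@@H](OC(C)=O)C[C@@](O)(C(C)C)[C@H]12 | intermediate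
27 | C10 allylic alcohol, (1S,2S,4R,5S,6S,10S), C10–OH cis to the C1 methyl | C/C=C(/C)C(=O)O[C@H]1CC(C)=C[C@H](O)[C@@]2(C)[C@@H](OC(C)=O)C[C@@](O)(C(C)C)[C@H]12 | intermediate
28 | benzoyl chloride | O=C(Cl)c1ccccc1 | starting material
29 | CNP0248576.1, (1R,2S,4R,5S,6S,10S) | C/C=C(/C)C(=O)O[C@H]1CC(C)=C[C@H](OC(=O)c2ccccc2)[C@@]2(C)[C@@H](OC(C)=O)C[C@@](O)(C(C)C)[C@H]12 | target

Total step count: 19. Longest linear sequence: 19 steps.

**Steps most likely to fail**

Step 8. C5 may add to the other face of C1 (silyloxy group outside instead of inside), which would leave C10 trans to the C2 oxygen and fix the quaternary centre irreversibly in the wrong sense. The fallback uses that same preference with the C2 epimer and resets C2 after ring closure. It sets out from 4: L-proline in place of D-proline should give the (2R)-anilinoxy ketone F1. The operations of steps 4 to 7 then give the (2R)-hydroxy ketone F2, the (2R)-silyloxy ketone F3, the epimeric enol ether acetal F4 and the epimeric bis(enol ether) F5. Electrolysis as in step 8 should give the 2-epi cyclopentane F6 with C1, C4 and C5 as required. Bu4NF in THF removes both silyl groups to give the 2-epi diol F7, and Dess–Martin periodinane oxidises only the secondary hydroxyl to the C2 ketol F8. Me4NBH(OAc)3 in AcOH/MeCN at −20 °C (Evans–Saksena reduction, hydride delivered from the face of the C4 hydroxyl) should give the (2S) anti-diol F9. t-BuMe2SiOTf/2,6-lutidine at −78 °C silylates the secondary hydroxyl to the mono-silyl ether F10, and Et3SiOTf/2,6-lutidine gives 12, where the route is rejoined.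

Step 9. The two acetals may not be discriminated, or the crowded C6 acetal may be slow to form the pyridinium salt and revert to an enol ether. The fallback differentiates the termini at the aldehyde stage. It sets out from 12: 2 M HCl in THF cleaves both acetals and the triethylsilyl ether to the dialdehyde F11. Indium-mediated Barbier allylation (indium powder, methallyl bromide, THF/H2O), which is accelerated and directed by the neighbouring free C4 hydroxyl, should add only at C6 and give the C6 homoallylic alcohol F12; the C10 aldehyde is neopentyl, shielded by the cis silyl ether and has no chelating neighbour. Esterification as in step 12 gives the angelate aldehyde F13, and HF·pyridine removes the silyl ether to give 20, where the route is rejoined.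

Step 7. The C6 oxocarbenium ion may be captured by the C1=C10 enol ether (six-membered ring), or the allylic C2 silyl ether may ionise under the silyl triflate. The fallback reverses the order of the two enol ether formations. It sets out from 8: Me3SiOTf/i-Pr2NEt forms the C5=C6 enol ether while the ketone is held as the trimethylsilyl enol ether F14. KF in MeOH returns the ketone, giving the enol ether ketone F15. Wittig methoxymethylenation as in step 6, now under purely basic conditions, gives 11, where the route is rejoined.

**Further compounds**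
F1 | step 8 | (2R)-anilinoxy ketone, C2 epimer of 6 | CC(=O)[C@H](ONc1ccccc1)C[C@@](O[Si](CC)(CC)CC)(C(C)C)CC(OC)OC
F2 | step 8 | (2R)-hydroxy ketone, C2 epimer of 7 | CC(=O)[C@H](O)C[C@@](O[Si](CC)(CC)CC)(C(C)C)CC(OC)OC
F3 | step 8 | (2R)-silyloxy ketone, C2 epimer of 8 | CC(=O)[C@H](O[Si](C)(C)C(C)(C)C)C[C@@](O[Si](CC)(CC)CC)(C(C)C)CC(OC)OC
F4 | step 8 | epimeric enol ether acetal, C2 epimer of 10 | CO/C=C(C)/[C@H](O[Si](C)(C)C(C)(C)C)C[C@@](O[Si](CC)(CC)CC)(C(C)C)CC(OC)OC
F5 | step 8 | epimeric bis(enol ether), C2 epimer of 11 | CO/C=C(C)/[C@H](O[Si](C)(C)C(C)(C)C)C[C@@](O[Si](CC)(CC)CC)(C(C)C)/C=C/OC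
F6 | step 8 | 2-epi cyclopentane bis(dimethyl acetal) | COC(OC)[C@@]1(C)[C@H](O[Si](C)(C)C(C)(C)C)C[C@@](O[Si](CC)(CC)CC)(C(C)C)[C@@H]1C(OC)OC
F7 | step 8 | 2-epi diol bis(dimethyl acetal) | COC(OC)[C@@]1(C)[C@H](O)C[C@@](O)(C(C)C)[C@@H]1C(OC)OC
F8 | step 8 | C2 ketol bis(dimethyl acetal) | COC(OC)[C@@]1(C)C(=O)C[C@@](O)(C(C)C)[C@@H]1C(OC)OC
F9 | step 8 | (2S) anti-diol bis(dimethyl acetal) | COC(OC)[C@@]1(C)[C@@H](O)C[C@@](O)(C(C)C)[C@@H]1C(OC)OC
F10 | step 8 | mono-silyl ether, C2–OTBS and free C4–OH bis(dimethyl acetal) | COC(OC)[C@@]1(C)[C@@H](O[Si](C)(C)C(C)(C)C)C[C@@](O)(C(C)C)[C@@H]1C(OC)OC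
F11 | step 9 | dialdehyde, C6 and C10 aldehydes with C2–OTBS and free C4–OH | O=C[C@@]1(C)[C@@H](O[Si](C)(C)C(C)(C)C)C[C@@](O)(C(C)C)[C@@H]1C=O
F12 | step 9 | C6 homoallylic alcohol with free C10 aldehyde | O=C[C@@]1(C)[C@@H](O[Si](C)(C)C(C)(C)C)C[C@@](O)(C(C)C)[C@@H]1[C@@H](O)CC(C)=C
F13 | step 9 | angelate aldehyde, C6 angelate with free C10 aldehyde and C2–OTBS | O=C[C@@]1(C)[C@@H](O[Si](C)(C)C(C)(C)C)C[C@@](O)(C(C)C)[C@@H]1[C@@H](OC(=O)/C(C)=C\C)CC(C)=C
F14 | step 7 | trimethylsilyl enol ether of the C1 ketone with C5=C6 methyl enol ether | C=C(O[Si](C)(C)C)[C@@H](O[Si](C)(C)C(C)(C)C)C[C@@](O[Si](CC)(CC)CC)(C(C)C)/C=C/OC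
F15 | step 7 | enol ether ketone, C1 methyl ketone with C5=C6 methyl enol ether | CC(=O)[C@@H](O[Si](C)(C)C(C)(C)C)C[C@@](O[Si](CC)(CC)CC)(C(C)C)/C=C/OC
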